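The data were generated by integration with constants of no real substance.

57.1% of the Sub charged is what stays in Sunday's flask if each Rgt takes one Sub and nothing else touches Sub. Call this fraction left the stop line. In Sunday's flask Rgt is the limiting reagent, so:

stop line = (Sub charged − Rgt charged) / Sub charged = (1400 mM − 600 mM) / 1400 mM = 57.1%

You are taking over Sunday's flask of Sub and Rgt, which give Prd. Keep it closed, stirred and at the temperature of the two earlier runs.

| flask | Sub | Rgt | time |
|---|---|---|---|
| Thursday's | 200 mM | 600 mM |  |
| Tuesday's | 600 mM | 600 mM |  |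
| Sunday's | 1400 mM | 600 mM | 5.1 h |

| run | time / h | [Sub] / mM |
|---|---|---|
| Thursday's run | 0.23 | 176.8 |
| Thursday's run | 0.69 | 139.9 |
| Thursday's run | 1.3 | 105.4 |
| Thursday's run | 2.1 | 74.0 |
| Thursday's run | 3.0 | 51.3 |
| Thursday's run | 4.0 | 33.0 |
| Thursday's run | 5.1 | 22.3 |
| Tuesday's run | 0.23 | 528.5 |
| Tuesday's run | 0.69 | 422.1 |
| Tuesday's run | 1.3 | 330.9 |
| Tuesday's run | 2.1 | 254.7 |
| Tuesday's run | 3.0 | 196.6 |
| Tuesday's run | 4.0 | 155.5 |
| Tuesday's run | 5.1 | 122.6 |

(readings scatter by 0.6 mM)

- order of the initial rate in [Sub], near the charge of the Thursday's run, the rate being that where two percent of its Sub are Prd (one fixed amount of Prd, the same in the runs compared)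
- Sub in the Sunday's run at 5.1 h, as a share of the Sub charged

- Overall: Sub + Rgt -> Prd.
- Constant volume, constant temperature.
- "The second partner" is Rgt.
- An order is taken over about fifteen percent of the charge, up and down.

Expect to find less Sub than the stop line. At equal charges, Sub + Rgt by itself gives a straight line for the reciprocal of [Sub] against time, and Tuesday's readings bend:

slope over the last two readings ÷ slope over the first two = 1.51

The forecast reads the same bend, “Sub is disappearing by something beyond Rgt”. It gives an order of 1.05 (0.95 to 1.2) and 45% of Sunday's Sub left (36% to 57%).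

The simulation gives an order of 1.0 and leaves 32.3% of Sunday's Sub at 5.1 h. That is 25 percentage points under the stop line, and lower than the forecast's low end.

    Sub + Rgt → Prd (0.8352 M⁻¹ h⁻¹)
    2 Sub → Z (0.05508 M⁻¹ h⁻¹)
    Sub → E (0.02088 h⁻¹)

Of that gap, 19 points comes from the reaction of 2 Sub to Z. Its rate goes with [Sub] squared, and Sunday's charge of Sub is higher than in the other two runs. In Sunday's run without that reaction, the Sub left at 5.1 h rises to 51.5%, which is 5.6 points under the stop line.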